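Readings and results are calculated with made-up constants, noise included.

**Slow tail.** Slowness shows in the elm run after its first reading: complex with two exchanged reads 5% to 6%, while complex with one exchanged sinks from 15% to 8% by 90.0 s.

| setting | elm | birch | larch | alpha | epsilon | gamma |
|---|---|---|---|---|---|---|
| starting complex | 0.30 M | 0.30 M | 0.30 M | 0.30 M | 0.30 M | 0.30 M |
| incoming ligand | 0.18 M | 0.34 M | 0.75 M | 0.900 M | 0.150 M | 0.240 M |
| remark | run made earlier | run made earlier | run made earlier |  |  |  |
| time |  |  |  | 3.0 min | 3.0 min | 3.0 min |

| run | time / s | complex with two exchanged / % | complex with one exchanged / % |
|---|---|---|---|
| elm | 12.0 | 5 | 15 |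
| elm | 30.0 | 5 | 12 |
| elm | 60.0 | 6 | 10 |
| elm | 90.0 | 6 | 8 |
| birch | 12.0 | 15 | 20 |
| birch | 30.0 | 15 | 16 |
| birch | 60.0 | 17 | 15 |
| birch | 90.0 | 13 | 13 |
| larch | 25.0 | 46 | 12 |
| larch | 50.0 | 44 | 12 |
| larch | 60.0 | 50 | 16 |
| larch | 90.0 | 44 | 13 |

(each reading ± 1.5 percentage points)

- what is said of complex with one exchanged includes crystals
- crystals is a solid; its amount is given per volume of the solution
- steps that have been proposed: starting complex + incoming ligand -> leaving ligand + complex with one exchanged; complex with one exchanged + incoming ligand -> leaving ligand + complex with two exchanged; complex with two exchanged + incoming ligand -> leaving ligand + complex with three exchanged; complex with three exchanged + incoming ligand -> leaving ligand + complex with four exchanged; crystals <-> complex with one exchanged; incoming ligand -> decomposed reagent; complex with one exchanged -> over-reaction product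

* which of these holds the largest part of the starting complex at the end of alpha (complex with one exchanged / starting complex / complex with three exchanged / complex with four exchanged / complex with two exchanged)
* which of these holds the largest part of the starting complex at the end of epsilon (complex with one exchanged / starting complex / complex with three exchanged / complex with four exchanged / complex with two exchanged)
* which of these holds the largest part of the starting complex at the end of gamma (complex with one exchanged / starting complex / complex with three exchanged / complex with four exchanged / complex with two exchanged)
* final complex with two exchanged in epsilon, as a percentage of the starting complex charged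

**Captured share.** The fast part can be counted by what it leaves. At its first reading elm gives 41.7%: this is the captured share, the exchanges made per incoming ligand charged, each complex with two exchanged counted as two. Birch reads 44.1% and larch 41.6%, at the same 0.30 M of starting complex. Carried to the new flasks, the exchanges per starting complex reckon as the share times c(incoming ligand)/c(starting complex): 1.25 in alpha, 0.333 in gamma, 0.208 in epsilon.

**Epsilon curve.** My own reckoning for epsilon: complex with two exchanged starts with zero slope, for its rate goes with c(complex with one exchanged), and none of that is charged. While little has reacted it grows as the square of the exchanges, so the mean elm level scales to 3.82%. The reckoning puts the knee early, as complex with two exchanged in elm reads 5% by 12.0 s, and carries this level to the end of epsilon. It gives complex with one exchanged 13.2% at the knee, sinking slowly after it, and starting complex near 83.0%.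

**The forecast.** It names complex with two exchanged for alpha, starting complex for epsilon, starting complex for gamma, and 4% (2.5% to 5.5%), from “a steady ~42% of the ligand charged in each run”.

    starting complex + incoming ligand → leaving ligand + complex with one exchanged (k = 0.350 /M/s)
    complex with one exchanged + incoming ligand → leaving ligand + complex with two exchanged (k = 1.20 /M/s)
    complex with two exchanged + incoming ligand → leaving ligand + complex with three exchanged (k = 0.0110 /M/s)
    complex with three exchanged + incoming ligand → leaving ligand + complex with four exchanged (k = 0.190 /M/s)
    crystals ⇌ complex with one exchanged, rate k5*(cs5 - [complex with one exchanged]) while solid is left; crystals form when [complex with one exchanged] > cs5 (solubility = 0.250 M, k = 9.40 /s)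
    incoming ligand → decomposed reagent (k = 0.160 /s)
    complex with one exchanged → over-reaction product (k = 0.00320 /s)

**In the flask.** Alpha ends with complex with two exchanged at 54.7%, gamma with starting complex at 74.5%, epsilon with starting complex at 83.0% and 4.52% of complex with two exchanged. In epsilon, decomposition and the first exchange ran together, with ligand half-lives of 0.072 min and 0.12 min by these steps at 0.0406 min, and incoming ligand, the limiting reagent, stands at 0% by 1.50 min. Complex with one exchanged in epsilon stands at 9.45% at 1.50 min and 7.09% at 3.00 min. Leaving ligand in epsilon gives a share of 43.1% at 3.00 min. For a further flask like epsilon but with 0.60 M of incoming ligand, the share reckons 0.250 M of leaving ligand; that flask holds 0.264 M at 3.00 min.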